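**Plan**

1. Retrosynthesis: cut the C3–O angelate ester and the C11=C13 methylene; take the 3β,4β-diol/C5=C6 unit back, by way of a C6 selenide, to the 4-en-3-one; then cut C9–C10 (ring B) and C6–C7.
2. Enabling feature: ring A carries oxygen at C3, a methyl at C4 and the methyl-bearing quaternary C10 para to C3. This is the pattern of a 2,4-dimethylphenol alkylated at its para carbon by a chain anchored at C5, so ring A is bought as an arene.
3. Forward: 2,6-dimethylbenzoic acid is converted to the 3-methoxybenzylic Grignard reagent, which is added (copper, chiral diphosphine) to 5,6-dihydro-2H-pyran-2-one (C6–C7); BBr3/MeOH unmasks phenol, C9 bromide and methyl ester; KOt-Bu closes ring B by para C-alkylation.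
4. Ring A is then adjusted: C1=C2 hydrogenation, C6 selenenylation, C3 reduction, selenoxide [2,3] shift to the 4β-hydroxy-5-ene; the ester is α-methylenated on the silylated diol and the C3 hydroxyl is angeloylated last.
5. Stereochemistry: C7 from the catalyst; C10 from C7 through a chair transition state; C3 from axial hydride delivery; C4 from the suprafacial shift of a 6β-selenoxide; the Z alkene from angelic acid.

Key step: step 7

Remark: atoms are labelled with eudesmane numbers (C1–C15); the copper catalyst of step 5 is assumed to give the S lactone with the ligand named, and the mirror-image ligand is to be used if the sense of induction proves opposite.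

**Step 1**
Reactants: 1 2,6-dimethylbenzoic acid
Product: 2 3-bromo-2,6-dimethylbenzoic acid
Conditions: Br2 (1.05 equiv), FeBr3 (5 mol %), AcOH, 25 °C
Reagents that add atoms: bromine, BrBr
Why: Electrophilic aromatic bromination; C3 is ortho to one methyl group, para to the other and meta to the carboxyl group, so all three substituents direct to the same carbon and one equivalent should stop at the monobromide.

**Step 2**
Reactants: 2 3-bromo-2,6-dimethylbenzoic acid
Product: 3 3-methoxy-2,6-dimethylbenzoic acid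
Conditions: NaOMe (5 equiv), CuBr (10 mol %), MeOH–DMF, 110 °C; then aq. HCl
Reagents that add atoms: sodium methoxide, C[O-].[Na+]
Why: Ullmann-type copper-catalysed methoxylation of an aryl bromide, which tolerates the carboxylate and a single ortho methyl group.

**Step 3**
Reactants: 3 3-methoxy-2,6-dimethylbenzoic acid
Product: 4 (3-methoxy-2,6-dimethylphenyl)methanol
Conditions: LiAlH4 (2 equiv), THF, 0 → 66 °C
Reagents that add atoms: none
Why: Hydride reduction of a carboxylic acid; the di-ortho-substituted acid needs reflux but no other group competes.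

**Step 4**
Reactants: 4 (3-methoxy-2,6-dimethylphenyl)methanol
Product: 5 2-(chloromethyl)-4-methoxy-1,3-dimethylbenzene
Conditions: SOCl2 (1.2 equiv), CH2Cl2, 0 → 25 °C
Reagents that add atoms: thionyl chloride, O=S(Cl)Cl
Why: Chlorodehydroxylation of an electron-rich benzylic alcohol by way of its chlorosulfite; the chloride is preferred to the bromide because it gives less Wurtz coupling in the next step.

**Step 5**
Reactants: 5 2-(chloromethyl)-4-methoxy-1,3-dimethylbenzene; 6 5,6-dihydro-2H-pyran-2-one
Product: 8 (4S)-4-[(3-methoxy-2,6-dimethylphenyl)methyl]oxan-2-one, via Grignard reagent 7 (not isolated)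
Conditions: Mg, Et2O, 0 °C; then 6, CuBr·SMe2 (5 mol %), (R)-1-[(S_p)-2-(diphenylphosphino)ferrocenyl]ethyldicyclohexylphosphine (6 mol %), t-BuOMe, −78 °C, slow addition; aq. NH4Cl
Reagents that add atoms: none
Why: Copper-catalysed asymmetric conjugate addition of a Grignard reagent to an α,β-unsaturated δ-lactone; the chiral diphosphine–copper complex selects the enantioface at C7, and low temperature with slow addition should suppress 1,2-addition.

**Step 6**
Reactants: 8 (4S)-4-[(3-methoxy-2,6-dimethylphenyl)methyl]oxan-2-one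
Product: 10 methyl (3R)-5-bromo-3-[(3-hydroxy-2,6-dimethylphenyl)methyl]pentanoate, via bis(dibromoboryl) intermediate 9 (not isolated)
Conditions: BBr3 (4 equiv), CH2Cl2, −78 → 25 °C; then MeOH, 0 → 25 °C
Reagents that add atoms: boron tribromide, BrB(Br)Br; methanol, CO
Why: Lewis-acid ether and lactone cleavage: BBr3 demethylates the aryl ether and opens the lactone by bromide attack at the O–CH2 carbon C9, and methanolysis of the acyloxyborane gives the methyl ester; C7 is untouched and its descriptor changes to R only because bromine raises the priority of the C8 branch.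

**Step 7**
Reactants: 10 methyl (3R)-5-bromo-3-[(3-hydroxy-2,6-dimethylphenyl)methyl]pentanoate
Product: 12 methyl 2-[(2R,4aS)-4a,8-dimethyl-7-oxo-1,2,3,4,4a,7-hexahydronaphthalen-2-yl]acetate, via potassium phenoxide 11 (not isolated)
Conditions: KOt-Bu (1.05 equiv), t-BuOH (0.005 M), 80 °C
Reagents that add atoms: none
Why: One equivalent of KOt-Bu deprotonates only the phenol, and phenoxide 11 displaces the primary bromide at C9 through its para carbon C10 in an intramolecular SN2 reaction, giving a cyclohexa-2,5-dienone that cannot rearomatise because C10 is quaternary. The closest known reaction type is the intramolecular para C-alkylation of meta-tethered phenoxides to ring-fused cyclohexadienones (aryl participation of the Ar2-6 kind). Ring B closes in a 6-exo-tet mode through a chair-like transition state. The new stereocentre C10 is controlled by C7: the chair places the CH2CO2Me arm equatorial while the C10 methyl group stays perpendicular to the ring A plane (axial on ring B), which gives the cis (7β,10β) relation, and the minor trans isomer should be separable by chromatography. The step needs attack through C10 and not through the other methyl-bearing carbon C4 or through oxygen: closure on oxygen would need an eight-membered ring, hydrogen bonding by t-BuOH favours carbon over oxygen, and C10 bears the largest carbon coefficient of the phenoxide HOMO, is less crowded than C4 (which lies next to the solvated O–K group) and leads to the more stable cross-conjugated dienone. High dilution suppresses intermolecular O-alkylation.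

**Step 8**
Reactants: 12 methyl 2-[(2R,4aS)-4a,8-dimethyl-7-oxo-1,2,3,4,4a,7-hexahydronaphthalen-2-yl]acetate
Product: 13 methyl 2-[(2R,4aS)-4a,8-dimethyl-7-oxo-1,2,3,4,4a,5,6,7-octahydronaphthalen-2-yl]acetate
Conditions: H2 (1 atm), RhCl(PPh3)3 (10 mol %), toluene–EtOH, 25 °C
Reagents that add atoms: none
Why: Homogeneous hydrogenation with RhCl(PPh3)3 reduces the disubstituted C1=C2 bond of the cross-conjugated dienone and leaves the tetrasubstituted C4=C5 bond, as is known for 4-methyl-1,4-dien-3-ones of the santonin type.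

**Step 9**
Reactants: 13 methyl 2-[(2R,4aS)-4a,8-dimethyl-7-oxo-1,2,3,4,4a,5,6,7-octahydronaphthalen-2-yl]acetate
Product: 14 methyl 2-[(2S,4aS)-7-(tert-butyldimethylsilyloxy)-4a,8-dimethyl-2,3,4,4a,5,6-hexahydronaphthalen-2-yl]acetate
Conditions: TBSOTf (1.3 equiv), Et3N (2.5 equiv), CH2Cl2, 0 → 25 °C
Reagents that add atoms: tert-butyldimethylsilyl trifluoromethanesulfonate, CC(C)(C)[Si](C)(C)OS(=O)(=O)C(F)(F)F
Why: Soft enolisation with a silyl triflate and an amine under equilibrating conditions should give the extended 3,5-dienol silyl ether, while the ester is not enolised.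

**Step 10**
Reactants: 14 methyl 2-[(2S,4aS)-7-(tert-butyldimethylsilyloxy)-4a,8-dimethyl-2,3,4,4a,5,6-hexahydronaphthalen-2-yl]acetate
Product: 15 methyl 2-[(1R,2S,4aS)-4a,8-dimethyl-7-oxo-1-(phenylselanyl)-1,2,3,4,4a,5,6,7-octahydronaphthalen-2-yl]acetate
Conditions: PhSeCl (1.05 equiv), CH2Cl2, −78 °C
Reagents that add atoms: benzeneselenenyl chloride, Cl[Se]c1ccccc1
Why: Electrophilic γ-selenenylation of a silyl dienol ether at C6, the α carbon C4 being blocked by its methyl group; axial attack through a chair-like ring B should place selenium on the β face, as other electrophiles do on 3,5-dienol ethers of this ring system.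

**Step 11**
Reactants: 15 methyl 2-[(1R,2S,4aS)-4a,8-dimethyl-7-oxo-1-(phenylselanyl)-1,2,3,4,4a,5,6,7-octahydronaphthalen-2-yl]acetate
Product: 16 methyl 2-[(1R,2S,4aS,7S)-7-hydroxy-4a,8-dimethyl-1-(phenylselanyl)-1,2,3,4,4a,5,6,7-octahydronaphthalen-2-yl]acetate
Conditions: NaBH4, CeCl3·7H2O, MeOH, −40 °C
Reagents that add atoms: none
Why: Luche 1,2-reduction; axial hydride delivery to C3 from the α face, anti to the C10 methyl group, gives the equatorial 3β-alcohol, and the allylic selenide and the ester are inert.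

**Step 12**
Reactants: 16 methyl 2-[(1R,2S,4aS,7S)-7-hydroxy-4a,8-dimethyl-1-(phenylselanyl)-1,2,3,4,4a,5,6,7-octahydronaphthalen-2-yl]acetate
Product: 19 methyl 2-[(2S,4aS,7S,8R)-7,8-dihydroxy-4a,8-dimethyl-2,3,4,4a,5,6,7,8-octahydronaphthalen-2-yl]acetate, via selenoxide 17 (not isolated), via selenenate ester 18 (not isolated)
Conditions: 30% H2O2, pyridine, CH2Cl2, 0 → 25 °C
Reagents that add atoms: hydrogen peroxide, OO
Why: Oxidation to the allylic selenoxide is followed by its [2,3]-sigmatropic shift (the selenium counterpart of the Mislow–Evans rearrangement), which is suprafacial, so oxygen arrives at C4 on the β face that carried selenium at C6 while the double bond moves to C5=C6; the selenenate is cleaved in the oxidising aqueous medium.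

**Step 13**
Reactants: 19 methyl 2-[(2S,4aS,7S,8R)-7,8-dihydroxy-4a,8-dimethyl-2,3,4,4a,5,6,7,8-octahydronaphthalen-2-yl]acetate
Product: 20 methyl 2-[(2S,4aS,7S,8R)-4a,8-dimethyl-7,8-bis(triethylsilyloxy)-2,3,4,4a,5,6,7,8-octahydronaphthalen-2-yl]acetate
Conditions: TESOTf (3 equiv), 2,6-lutidine (5 equiv), CH2Cl2, −78 → 0 °C
Reagents that add atoms: triethylsilyl trifluoromethanesulfonate, CC[Si](CC)(CC)OS(=O)(=O)C(F)(F)F
Why: Silyl ether formation with a silyl triflate, reactive enough for the hindered tertiary allylic alcohol, removes both acidic protons before the enolate step.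

**Step 14**
Reactants: 20 methyl 2-[(2S,4aS,7S,8R)-4a,8-dimethyl-7,8-bis(triethylsilyloxy)-2,3,4,4a,5,6,7,8-octahydronaphthalen-2-yl]acetate
Product: 22 methyl 3-(dimethylamino)-2-[(2R,4aS,7S,8R)-4a,8-dimethyl-7,8-bis(triethylsilyloxy)-2,3,4,4a,5,6,7,8-octahydronaphthalen-2-yl]propanoate (both epimers at the propanoate C2), via lithium enolate 21 (not isolated)
Conditions: LiN(i-Pr)2 (1.3 equiv), THF, −78 °C; then CH2=NMe2+ I− (3 equiv), −78 → 0 °C
Reagents that add atoms: dimethylmethyleneiminium iodide, C=[N+](C)C.[I-]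
Why: Mannich reaction of the ester enolate with a preformed iminium salt; C11 carries the only acidic C–H left, and the configuration of the new C11 centre is irrelevant because it becomes sp2 in the next step.

**Step 15**
Reactants: 22 methyl 3-(dimethylamino)-2-[(2R,4aS,7S,8R)-4a,8-dimethyl-7,8-bis(triethylsilyloxy)-2,3,4,4a,5,6,7,8-octahydronaphthalen-2-yl]propanoate
Product: 24 methyl 2-[(2R,4aS,7S,8R)-4a,8-dimethyl-7,8-bis(triethylsilyloxy)-2,3,4,4a,5,6,7,8-octahydronaphthalen-2-yl]prop-2-enoate, via trimethylammonium iodide 23 (not isolated)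
Conditions: MeI (10 equiv), THF, 25 °C; then DBU (3 equiv), 25 °C
Reagents that add atoms: none
Why: N-Methylation followed by base-induced β-elimination of trimethylamine (E1cB, Hofmann-type) gives the α-methylene ester under conditions that do not touch the silyl ethers.

**Step 16**
Reactants: 24 methyl 2-[(2R,4aS,7S,8R)-4a,8-dimethyl-7,8-bis(triethylsilyloxy)-2,3,4,4a,5,6,7,8-octahydronaphthalen-2-yl]prop-2-enoate
Product: 25 methyl 2-[(2R,4aS,7S,8R)-7,8-dihydroxy-4a,8-dimethyl-2,3,4,4a,5,6,7,8-octahydronaphthalen-2-yl]prop-2-enoate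
Conditions: HF·pyridine, pyridine, THF, 0 → 25 °C
Reagents that add atoms: none
Why: Fluoride-mediated desilylation under buffered conditions should spare the acrylate and avoid ionisation of the tertiary allylic alcohol.

**Step 17**
Reactants: 25 methyl 2-[(2R,4aS,7S,8R)-7,8-dihydroxy-4a,8-dimethyl-2,3,4,4a,5,6,7,8-octahydronaphthalen-2-yl]prop-2-enoate; 26 angelic acid
Product: 28 methyl 2-[(2R,4aS,7S,8R)-8-hydroxy-4a,8-dimethyl-7-{[(2Z)-2-methylbut-2-enoyl]oxy}-2,3,4,4a,5,6,7,8-octahydronaphthalen-2-yl]prop-2-enoate (CNP0283268.1), via mixed anhydride 27 (not isolated)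
Conditions: 26, 2,4,6-trichlorobenzoyl chloride, Et3N, toluene, 25 °C; then 25, 80 °C
Reagents that add atoms: none
Why: Yamaguchi esterification through the mixed anhydride should acylate only the secondary 3β-hydroxyl group, the tertiary C4 hydroxyl being too hindered, and run without DMAP it keeps the Z geometry of the angelate.

**Compound list**

1 | 2,6-dimethylbenzoic acid | Cc1cccc(C)c1C(=O)O | starting material
2 | 3-bromo-2,6-dimethylbenzoic acid | Cc1ccc(Br)c(C)c1C(=O)O | intermediate
3 | 3-methoxy-2,6-dimethylbenzoic acid | COc1ccc(C)c(C(=O)O)c1C | intermediate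
4 | (3-methoxy-2,6-dimethylphenyl)methanol | COc1ccc(C)c(CO)c1C | intermediate
5 | 2-(chloromethyl)-4-methoxy-1,3-dimethylbenzene | COc1ccc(C)c(CCl)c1C | intermediate
6 | 5,6-dihydro-2H-pyran-2-one | O=C1C=CCCO1 | starting material
7 | [(3-methoxy-2,6-dimethylphenyl)methyl]magnesium chloride | COc1ccc(C)c(C[Mg]Cl)c1C | intermediate
8 | (4S)-4-[(3-methoxy-2,6-dimethylphenyl)methyl]oxan-2-one | O=C1C[C@@H](Cc2c(C)ccc(OC)c2C)CCO1 | intermediate
9 | (3R)-5-bromo-3-{[3-(dibromoboryloxy)-2,6-dimethylphenyl]methyl}pentanoic dibromoborinic anhydride | Cc1ccc(OB(Br)Br)c(C)c1C[C@H](CC(=O)OB(Br)Br)CCBr | intermediate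
10 | methyl (3R)-5-bromo-3-[(3-hydroxy-2,6-dimethylphenyl)methyl]pentanoate | Cc1ccc(O)c(C)c1C[C@H](CC(=O)OC)CCBr | intermediate
11 | potassium 3-[(2R)-4-bromo-2-(2-methoxy-2-oxoethyl)butyl]-2,4-dimethylphenoxide | Cc1ccc([O-])c(C)c1C[C@H](CC(=O)OC)CCBr.[K+] | intermediate
12 | methyl 2-[(2R,4aS)-4a,8-dimethyl-7-oxo-1,2,3,4,4a,7-hexahydronaphthalen-2-yl]acetate | COC(=O)C[C@H]1CC2=C(C)C(=O)C=C[C@]2(C)CC1 | intermediate
13 | methyl 2-[(2R,4aS)-4a,8-dimethyl-7-oxo-1,2,3,4,4a,5,6,7-octahydronaphthalen-2-yl]acetate | COC(=O)C[C@H]1CC2=C(C)C(=O)CC[C@]2(C)CC1 | intermediate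
14 | methyl 2-[(2S,4aS)-7-(tert-butyldimethylsilyloxy)-4a,8-dimethyl-2,3,4,4a,5,6-hexahydronaphthalen-2-yl]acetate | COC(=O)C[C@H]1C=C2C(C)=C(O[Si](C)(C)C(C)(C)C)CC[C@]2(C)CC1 | intermediate
15 | methyl 2-[(1R,2S,4aS)-4a,8-dimethyl-7-oxo-1-(phenylselanyl)-1,2,3,4,4a,5,6,7-octahydronaphthalen-2-yl]acetate | COC(=O)C[C@H]1[C@@H]([Se]c3ccccc3)C2=C(C)C(=O)CC[C@]2(C)CC1 | intermediate
16 | methyl 2-[(1R,2S,4aS,7S)-7-hydroxy-4a,8-dimethyl-1-(phenylselanyl)-1,2,3,4,4a,5,6,7-octahydronaphthalen-2-yl]acetate | COC(=O)C[C@H]1[C@@H]([Se]c3ccccc3)C2=C(C)[C@@H](O)CC[C@]2(C)CC1 | intermediate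
17 | selenoxide of 16 (6β-phenylseleninyl; configuration at selenium open) | COC(=O)C[C@H]1[C@@H]([Se](=O)c3ccccc3)C2=C(C)[C@@H](O)CC[C@]2(C)CC1 | intermediate
18 | methyl 2-[(2S,4aS,7S,8R)-7-hydroxy-4a,8-dimethyl-8-(phenylselanyloxy)-2,3,4,4a,5,6,7,8-octahydronaphthalen-2-yl]acetate | COC(=O)C[C@H]1C=C2[C@@](C)(O[Se]c3ccccc3)[C@@H](O)CC[C@]2(C)CC1 | intermediate
19 | methyl 2-[(2S,4aS,7S,8R)-7,8-dihydroxy-4a,8-dimethyl-2,3,4,4a,5,6,7,8-octahydronaphthalen-2-yl]acetate | COC(=O)C[C@H]1C=C2[C@@](C)(O)[C@@H](O)CC[C@]2(C)CC1 | intermediate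
20 | methyl 2-[(2S,4aS,7S,8R)-4a,8-dimethyl-7,8-bis(triethylsilyloxy)-2,3,4,4a,5,6,7,8-octahydronaphthalen-2-yl]acetate | COC(=O)C[C@H]1C=C2[C@@](C)(O[Si](CC)(CC)CC)[C@@H](O[Si](CC)(CC)CC)CC[C@]2(C)CC1 | intermediate
21 | lithium enolate of 20 (enolate geometry open) | COC(O[Li])=C[C@H]1C=C2[C@@](C)(O[Si](CC)(CC)CC)[C@@H](O[Si](CC)(CC)CC)CC[C@]2(C)CC1 | intermediate
22 | methyl 3-(dimethylamino)-2-[(2R,4aS,7S,8R)-4a,8-dimethyl-7,8-bis(triethylsilyloxy)-2,3,4,4a,5,6,7,8-octahydronaphthalen-2-yl]propanoate (both epimers at the propanoate C2) | COC(=O)C(CN(C)C)[C@H]1C=C2[C@@](C)(O[Si](CC)(CC)CC)[C@@H](O[Si](CC)(CC)CC)CC[C@]2(C)CC1 | intermediate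
23 | trimethylammonium iodide from 22 | COC(=O)C(C[N+](C)(C)C)[C@H]1C=C2[C@@](C)(O[Si](CC)(CC)CC)[C@@H](O[Si](CC)(CC)CC)CC[C@]2(C)CC1.[I-] | intermediate
24 | methyl 2-[(2R,4aS,7S,8R)-4a,8-dimethyl-7,8-bis(triethylsilyloxy)-2,3,4,4a,5,6,7,8-octahydronaphthalen-2-yl]prop-2-enoate | C=C(C(=O)OC)[C@H]1C=C2[C@@](C)(O[Si](CC)(CC)CC)[C@@H](O[Si](CC)(CC)CC)CC[C@]2(C)CC1 | intermediate
25 | methyl 2-[(2R,4aS,7S,8R)-7,8-dihydroxy-4a,8-dimethyl-2,3,4,4a,5,6,7,8-octahydronaphthalen-2-yl]prop-2-enoate | C=C(C(=O)OC)[C@H]1C=C2[C@@](C)(O)[C@@H](O)CC[C@]2(C)CC1 | intermediate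
26 | angelic acid, (2Z)-2-methylbut-2-enoic acid | C/C=C(/C)C(=O)O | starting material
27 | (2Z)-2-methylbut-2-enoic 2,4,6-trichlorobenzoic anhydride | C/C=C(/C)C(=O)OC(=O)c1c(Cl)cc(Cl)cc1Cl | intermediate
28 | methyl 2-[(2R,4aS,7S,8R)-8-hydroxy-4a,8-dimethyl-7-{[(2Z)-2-methylbut-2-enoyl]oxy}-2,3,4,4a,5,6,7,8-octahydronaphthalen-2-yl]prop-2-enoate | C=C(C(=O)OC)[C@H]1C=C2[C@](C)(CC[C@H](OC(=O)/C(C)=C\C)[C@]2(C)O)CC1 | target

**Step count**

Total step count: 17. Longest linear sequence: 17 steps (1 to 28); 6 and 26 enter as purchased materials.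

**Steps most likely to fail**

Step 7. What may go wrong: ring closure through the other methyl-bearing carbon C4 (ortho to oxygen), or closure with little preference between the two chairs at C10. No change of leaving group can exclude the C4 pathway, because C4 and C10 both adjoin the anchoring carbon C5. The fallback sets out from 6 and returns at 13, and builds ring B without an arene so that C10 is the only nucleophilic carbon. The SAMP hydrazone of butan-2-one F1 (from butan-2-one and (S)-1-amino-2-(methoxymethyl)pyrrolidine; the antipode if the opposite sense is found) is lithiated at its methyl group with LiN(i-Pr)2 and added 1,4 to 6 to give hydrazone lactone F2, the auxiliary setting C7. Two-phase hydrolysis with aqueous oxalic acid releases keto lactone F3. HBr in AcOH and then MeOH open the lactone, as in step 6, to bromo keto ester F4. KOt-Bu then closes ring B by alkylation of the ketone enolate at C10 (attack from C6 would give a four-membered ring) to cyclohexanone F5. Condensation with (R)-1-phenylethylamine gives imine F6, whose enamine tautomer adds to pent-1-en-3-one on the face set by the amine; mild acid hydrolysis gives diketone F7 with the quaternary C10 cis to the C7 arm. NaOMe in MeOH closes ring A by aldol condensation (Robinson annulation) to enone 13.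

Step 5. What may go wrong: the hindered benzylic Grignard reagent may add 1,2 to the lactone, couple with its own chloride, or add with low enantioselectivity. The fallback sets out from 5 and returns at 8, and separates carbon–carbon bond formation from asymmetric induction. Zinc insertion into 5 (Zn dust, LiCl, THF) gives benzylzinc chloride F9. Negishi coupling of F9 (Pd(PPh3)4, zerovalent palladium, THF, 50 °C) with the enol tosylate F8 (from oxane-2,4-dione, TsCl and Et3N) gives the achiral unsaturated lactone F10. Copper hydride conjugate reduction (CuCl2, (S)-p-Tol-BINAP or its antipode as required, NaOt-Bu, polymethylhydrosiloxane, toluene) then sets C7 and gives 8.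

Step 10. What may go wrong: attack of the selenium electrophile on the α face of C6 or at C4, or epimerisation of the axial 6β-selenide; each would carry the oxygen to the wrong face of C4 or to the wrong carbon in step 12. The fallback sets out from 13 and returns at 19, and delivers the oxygen to the β face of C4 from the C3 hydroxyl instead. Luche reduction of 13 gives allylic alcohol F11. VO(acac)2 with t-BuOOH epoxidises C4=C5 on the face of the hydroxyl to the 4β,5β-epoxy alcohol F12. Me3SiOTf with DBU opens the epoxide eliminatively: the C3 silyloxy group disfavours cleavage of the C4–O bond, so the C5–O bond breaks and only C6 offers hydrogens, giving the bis(trimethylsilyl) ether F13. K2CO3 in MeOH then gives 19.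

**Further compounds**

F1 | step 7 | (2S)-N-(butan-2-ylidene)-2-(methoxymethyl)pyrrolidin-1-amine | CCC(C)=NN1CCC[C@H]1COC
F2 | step 7 | (4S)-4-(2-{[(2S)-2-(methoxymethyl)pyrrolidin-1-yl]imino}butyl)oxan-2-one | O=C1C[C@@H](CC(CC)=NN2CCC[C@H]2COC)CCO1
F3 | step 7 | (4R)-4-(2-oxobutyl)oxan-2-one | O=C1C[C@@H](CC(=O)CC)CCO1
F4 | step 7 | methyl (3R)-3-(2-bromoethyl)-5-oxoheptanoate | CCC(=O)C[C@H](CC(=O)OC)CCBr
F5 | step 7 | methyl 2-[(1R)-4-methyl-3-oxocyclohexyl]acetate (both epimers at C4) | COC(=O)C[C@H]1CC(=O)C(C)CC1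
F6 | step 7 | methyl 2-[(1R)-4-methyl-3-{[(1R)-1-phenylethyl]imino}cyclohexyl]acetate | COC(=O)C[C@H]1CC(=N[C@H](C)c2ccccc2)C(C)CC1
F7 | step 7 | methyl 2-[(1R,4S)-4-methyl-3-oxo-4-(3-oxopentyl)cyclohexyl]acetate | COC(=O)C[C@H]1CC(=O)[C@](C)(CCC(=O)CC)CC1
F8 | step 5 | 2-oxo-5,6-dihydro-2H-pyran-4-yl 4-methylbenzenesulfonate | Cc1ccc(cc1)S(=O)(=O)OC1=CC(=O)OCC1
F9 | step 5 | [(3-methoxy-2,6-dimethylphenyl)methyl]zinc chloride | COc1ccc(C)c(C[Zn]Cl)c1C
F10 | step 5 | 4-[(3-methoxy-2,6-dimethylphenyl)methyl]-5,6-dihydro-2H-pyran-2-one | COc1ccc(C)c(CC2=CC(=O)OCC2)c1C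
F11 | step 10 | methyl 2-[(2R,4aS,7S)-7-hydroxy-4a,8-dimethyl-1,2,3,4,4a,5,6,7-octahydronaphthalen-2-yl]acetate | COC(=O)C[C@H]1CC2=C(C)[C@@H](O)CC[C@]2(C)CC1
F12 | step 10 | 4β,5β-epoxide of F11 (eudesmane numbering; epoxide on the face of the 3β-hydroxyl) | COC(=O)C[C@H]1C[C@]23O[C@@]2(C)[C@@H](O)CC[C@]3(C)CC1
F13 | step 10 | methyl 2-[(2S,4aS,7S,8R)-4a,8-dimethyl-7,8-bis(trimethylsilyloxy)-2,3,4,4a,5,6,7,8-octahydronaphthalen-2-yl]acetate | COC(=O)C[C@H]1C=C2[C@@](C)(O[Si](C)(C)C)[C@@H](O[Si](C)(C)C)CC[C@]2(C)CC1
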